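## Retrosynthetic overview

- Target 29 comes from macrocycle 26 by double amine elimination and one desilylation. In 26 both acrylate units are masked as Me2NH adducts.
- Ring B (the trans γ-lactone) is made first. Ring A (the ten-membered carbocycle) is closed last, at C1–C2, by nickel-electrocatalytic decarboxylative alkenylation of the open-chain iodide/redox-active ester 25.
- Enabling feature: C1–C2 is the C(sp2)–C(sp3) joint of the 1,5-diene C10=C1–C2–C3–C4=C5 of ring A. C1 is a vinylic CH cis to C9, so it maps onto a stereodefined alkenyl iodide. C2 is an unbranched CH2, the radical left when a 4-enoic acid loses CO2. Ring B holds the arms C6 and C9 gauche.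
- The open chain comes from an anti-selective asymmetric chromium allylation (C7–C8) of aldehyde 6 with allylic chloride 19, followed by oxidative lactonisation.
- Both trisubstituted alkenes derive from a propargyl unit (acetate 1 or alcohol 13) plus allyl bromide: syn bromoallylation gives C1=C10, and anti carbomagnesiation/allylation gives C4=C5.

Key step: step 16

Remark: germacrane numbering is used (C14 = CH2OAc carbon, C15 = CH2O-acyl carbon, C11–C13 = lactone carbons); TBS = tert-butyldimethylsilyl, TBDPS = tert-butyldiphenylsilyl; 24–27 are carried as epimer mixtures at the two amine-bearing α-carbons, which step 17 erases; 18–19 are E/Z mixtures at the double bond that step 11 erases.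

## Route

Step 1
Reactants: 1 prop-2-yn-1-yl acetate; 2 allyl bromide
Product: 3 (E)-2-(bromomethylidene)pent-4-en-1-yl acetate
Conditions: PdBr2(PhCN)2 (3 mol %), 2 (6 equiv, neat), 0 °C to rt
Reagents that add atoms: none
Why: Palladium-catalysed bromoallylation of a terminal alkyne: syn-bromopalladation by divalent palladium places Br on the terminal carbon, and insertion of allyl bromide with β-bromide elimination then puts the allyl group cis to Br, so the C1=C10 geometry of the target (C9 cis to the future C2) is fixed here.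

Step 2
Reactants: 3 (E)-2-(bromomethylidene)pent-4-en-1-yl acetate
Product: 4 (E)-2-(iodomethylidene)pent-4-en-1-yl acetate
Conditions: NaI (2 equiv), CuI (10 mol %), trans-N,N'-dimethylcyclohexane-1,2-diamine (20 mol %), 1,4-dioxane, 100 °C
Reagents that add atoms: sodium iodide [Na+].[I-]
Why: Copper-catalysed vinylic Finkelstein reaction, which exchanges bromide for iodide with retention of the alkene geometry and supplies the halide that inserts fastest in step 16.

Step 3
Reactants: 4 (E)-2-(iodomethylidene)pent-4-en-1-yl acetate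
Product: 6 (E)-2-(iodomethylidene)-4-oxobutyl acetate, via diol 5 (not isolated)
Conditions: OsO4 (2 mol %), NaIO4 (4 equiv), 2,6-lutidine (2 equiv), dioxane–H2O 3:1, 0 °C to rt; used crude
Reagents that add atoms: sodium periodate [Na+].[O-]I(=O)(=O)=O; osmium tetroxide O=[Os](=O)(=O)=O
Why: Lemieux–Johnson cleavage, in which OsO4 should pick the monosubstituted alkene over the iodine- and acetoxymethyl-deactivated trisubstituted one while the lutidine buffer keeps the β,γ-unsaturated aldehyde from moving into conjugation.

Step 4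
Reactants: 7 2-methylidenepropane-1,3-diol
Product: 8 2-{[(TBS)oxy]methyl}prop-2-en-1-ol
Conditions: NaH (1.0 equiv), THF, 0 °C; TBSCl (1.0 equiv), rt
Reagents that add atoms: tert-butyldimethylsilyl chloride CC(C)(C)[Si](C)(C)Cl
Why: Monosilylation of a symmetrical diol through its sparingly soluble monosodium alkoxide, a standard O-silylation that stops after one hydroxyl.

Step 5
Reactants: 8 2-{[(TBS)oxy]methyl}prop-2-en-1-ol
Product: 9 tert-butyl{[2-(chloromethyl)prop-2-en-1-yl]oxy}dimethylsilane
Conditions: N-chlorosuccinimide, Me2S, CH2Cl2, −20 to 0 °C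
Reagents that add atoms: N-chlorosuccinimide O=C1CCC(=O)N1Cl
Why: Corey–Kim chlorination turns the allylic alcohol into the chloride under neutral conditions that leave the silyl ether and the 1,1-disubstituted alkene alone.

Step 6
Reactants: 10 ethyl 2-(hydroxymethyl)acrylate
Product: 11 ethyl 2-{[(TBDPS)oxy]methyl}acrylate
Conditions: TBDPSCl, imidazole, CH2Cl2, rt
Reagents that add atoms: tert-butyldiphenylsilyl chloride CC(C)(C)[Si](Cl)(c1ccccc1)c1ccccc1
Why: Imidazole-promoted O-silylation installs the acid-stable silyl group that must outlast the two TBS ethers in step 12.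

Step 7
Reactants: 11 ethyl 2-{[(TBDPS)oxy]methyl}acrylate
Product: 12 2-{[(TBDPS)oxy]methyl}acrylic acid
Conditions: LiOH·H2O, THF–H2O, 0 °C to rt; then 1 M HCl to pH 3
Reagents that add atoms: lithium hydroxide [Li+].[OH-]
Why: Saponification of the ethyl ester at low temperature, where hydroxide attacks the ester carbonyl faster than the hindered 2-substituted acrylate terminus.

Step 8
Reactants: 13 prop-2-yn-1-ol; 14 (3-bromopropoxy)(tert-butyl)dimethylsilane; 2 allyl bromide
Product: 17 (Z)-2-{3-[(TBS)oxy]propyl}hexa-2,5-dien-1-ol, via Grignard reagent 15 (not isolated), via vinylmagnesium chelate 16 (not isolated)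
Conditions: 14, Mg, THF (2.6 equiv of 15); 13, CuI (15 mol %), −10 °C to rt; then 2 (4 equiv), 0 °C; aq NH4Cl
Reagents that add atoms: none
Why: Copper-catalysed anti-carbomagnesiation of the propargylic magnesium alkoxide gives the five-membered chelate 16 with Mg cis to the CH2O group, and copper-mediated allylation with retention then sets the C4=C5 geometry (C15 cis to C6, C3 trans to C6).

Step 9
Reactants: 17 (Z)-2-{3-[(TBS)oxy]propyl}hexa-2,5-dien-1-ol; 9 tert-butyl{[2-(chloromethyl)prop-2-en-1-yl]oxy}dimethylsilane
Product: 18 (2Z)-6-(chloromethyl)-2-{3-[(TBS)oxy]propyl}-7-[(TBS)oxy]hepta-2,5-dien-1-ol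
Conditions: 9 (5 equiv), second-generation Hoveyda–Grubbs catalyst (7 mol %), 1,4-benzoquinone (10 mol %), CH2Cl2, 40 °C
Reagents that add atoms: none
Why: Olefin cross metathesis of a monosubstituted alkene with an excess of a 1,1-disubstituted partner builds the trisubstituted allylic chloride, whose E/Z ratio does not matter because step 11 erases this double bond.

Step 10
Reactants: 18 (2Z)-6-(chloromethyl)-2-{3-[(TBS)oxy]propyl}-7-[(TBS)oxy]hepta-2,5-dien-1-ol; 12 2-{[(TBDPS)oxy]methyl}acrylic acid
Product: 19 (2Z)-6-(chloromethyl)-2-{3-[(TBS)oxy]propyl}-7-[(TBS)oxy]hepta-2,5-dien-1-yl 2-{[(TBDPS)oxy]methyl}acrylate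
Conditions: EDC·HCl, DMAP (20 mol %), CH2Cl2, 0 °C to rt
Reagents that add atoms: none
Why: Steglich esterification of the primary allylic alcohol, run after the metathesis so that the acrylate cannot take part in ring-closing metathesis.

Step 11
Reactants: 19 allylic chloride ester; 6 (E)-2-(iodomethylidene)-4-oxobutyl acetate
Product: 21 (7R,8S)-anti homoallylic alcohol (C8 carbinol bearing the iodomethylidene/acetoxymethyl arm; C7 bearing the 3-[(TBS)oxy]prop-1-en-2-yl group plus the C6–C2 chain), via trimethylsilyl ether 20 (not isolated)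
Conditions: CrCl2 (10 mol %), valinol-derived 1,8-bis(oxazolin-2-yl)carbazole ligand (12 mol %, antipode chosen for Re-face attack), iPr2NEt (30 mol %), Mn (2 equiv), Me3SiCl (2 equiv), THF, rt; then aq citric acid, THF, 0 °C
Reagents that add atoms: none
Why: Catalytic asymmetric Nozaki–Hiyama allylation: the equilibrating allylchromium species reacts at its γ-carbon C7 through a chair transition state with both chains equatorial, which sets the anti (7R,8S) relation whatever the geometry of 19, and the chiral ligand on trivalent chromium directs attack to the Re face of 6 to set 8S, while the alkenyl iodide stays inert in the absence of nickel.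

Step 12
Reactants: 21 (7R,8S)-anti homoallylic alcohol
Product: 22 (7R,8S)-triol (free C8, C12 and chain-end hydroxyls; TBDPS retained)
Conditions: HF·pyridine, pyridine, THF, 0 °C
Reagents that add atoms: none
Why: Fluoride-mediated desilylation under pyridine buffering removes the two primary TBS ethers much faster than the bulkier TBDPS ether and leaves the esters untouched.

Step 13
Reactants: 22 (7R,8S)-triol
Product: 23 (Z)-6-[(2S,3R)-2-{(E)-2-(acetoxymethyl)-3-iodoallyl}-4-methylidene-5-oxotetrahydrofuran-3-yl]-4-[({2-[(TBDPS-oxy)methyl]acryloyl}oxy)methyl]hex-4-enoic acid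
Conditions: TEMPO (0.3 equiv), PhI(OAc)2 (5 equiv), MeCN–pH 7 buffer 1:1, rt
Reagents that add atoms: water O
Why: Oxoammonium (TEMPO/PhI(OAc)2) oxidation: the allylic C12 alcohol is oxidised, closes on the C8 hydroxyl and is oxidised on to the α-methylene-γ-lactone (ring B) with C7 and C8 untouched, while the terminal alcohol goes to the carboxylic acid in the aqueous medium.

Step 14
Reactants: 23 α-methylene lactone acid
Product: 24 bis(dimethylamine) adduct of 23 (lactone α-CH2NMe2; side chain 3-(dimethylamino)-2-[(TBDPS-oxy)methyl]propanoate)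
Conditions: Me2NH (2 M in THF, 6 equiv), THF, 0 °C to rt; pH 6.5 buffer wash to remove free amine
Reagents that add atoms: dimethylamine CNC
Why: Double aza-Michael addition masks both radical-accepting acrylate units, and the two new α-centres form as epimer mixtures that are of no consequence because step 17 removes them.

Step 15
Reactants: 24 bis(dimethylamine) adduct
Product: 25 N-acyloxyphthalimide (redox-active ester) of 24
Conditions: N-hydroxyphthalimide (1.1 equiv), DIC (1.1 equiv), DMAP (10 mol %), CH2Cl2, rt, dark
Reagents that add atoms: N-hydroxyphthalimide O=C1c2ccccc2C(=O)N1O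
Why: Carbodiimide coupling gives the redox-active ester, the tertiary amines acting only as spectators.

Step 16
Reactants: 25 N-acyloxyphthalimide
Product: 26 (7R,8S)-14-acetoxy-13-(dimethylamino)-15-{[3-(dimethylamino)-2-(TBDPS-oxymethyl)propanoyl]oxy}germacra-1(10),4-dien-12,8-olide
Conditions: NiCl2·6H2O (20 mol %), 2,2'-bipyridine (20 mol %), AgNO3 (0.3 equiv, plates silver nanoparticles on the cathode), LiCl (0.1 M), DMF, 2 mM in 25, undivided cell, Mg anode, reticulated vitreous carbon cathode, constant current, 2.2 F/mol, rt, dark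
Reagents that add atoms: none
Why: Proposed new method: zerovalent nickel(bipyridine) made at the cathode inserts into the carbon–iodine bond at C1 with retention, monovalent nickel or the cathode reduces the N-acyloxyphthalimide, which loses phthalimide anion and CO2 to give the primary C2 radical, the alkenylnickel centre of the same molecule captures it, and the trivalent nickel intermediate forms C1–C2 by reductive elimination. The closest known reaction type is the intermolecular nickel-electrocatalytic decarboxylative alkenylation of redox-active esters with alkenyl iodides that joins the 1,5-diene units of terpenes, and its ring-closing use for a medium ring is what is new. It closes ring A (ten-membered) end to end through an eleven-membered nickelacycle, with both new ring atoms endocyclic. No stereocentre is formed, and the C1=C10 and C4=C5 geometries carry over because insertion and reductive elimination are stereoretentive and the homoallylic radical should be captured before it can close reversibly to the cyclopropylcarbinyl radical. The step needs ring closure to beat chain-to-chain coupling, hydrogen abstraction and conjugate addition, which the 2 mM dilution, the cis C9/iodine arrangement on C10=C1, the gauche C6/C9 arms on ring B and the amine masks on both acrylates secure. It also needs carbon–iodine insertion to beat ionisation of the two allylic esters, which the iodide, the hindered trisubstituted alkenes and the charge limit secure.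

Step 17
Reactants: 26 masked macrocycle
Product: 28 (7R,8S)-14-acetoxy-15-{2-[(TBDPS-oxy)methyl]acryloyloxy}germacra-1(10),4,11(13)-trien-12,8-olide, via bis(trimethylammonium) diiodide 27 (not isolated)
Conditions: MeI (20 equiv), MeCN, rt; then sat. aq NaHCO3, CH2Cl2, rt
Reagents that add atoms: none
Why: Exhaustive N-methylation followed by mild-base E1cB (Hofmann-type) elimination of trimethylamine regenerates both 2-substituted acrylate units without touching C7, C8 or the ring alkenes.

Step 18
Reactants: 28 TBDPS ether of the target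
Product: 29 CNP0126545.1
Conditions: HF·pyridine, pyridine, THF, 0 °C to rt
Reagents that add atoms: none
Why: Fluoride-mediated cleavage of the last silyl ether under buffered, non-basic conditions that spare the acetate, the acrylate ester and the acid-sensitive cyclodecadiene.

## Compound list

1 | prop-2-yn-1-yl acetate | C#CCOC(C)=O | starting material
2 | allyl bromide | C=CCBr | starting material
3 | (E)-2-(bromomethylidene)pent-4-en-1-yl acetate (Br cis to the allyl CH2) | C=CC/C(COC(C)=O)=C\Br | intermediate
4 | (E)-2-(iodomethylidene)pent-4-en-1-yl acetate | C=CC/C(COC(C)=O)=C\I | intermediate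
5 | (E)-4,5-dihydroxy-2-(iodomethylidene)pentyl acetate (racemic at the carbinol) | OCC(O)C/C(COC(C)=O)=C\I | intermediate
6 | (E)-2-(iodomethylidene)-4-oxobutyl acetate | O=CC/C(COC(C)=O)=C\I | intermediate
7 | 2-methylidenepropane-1,3-diol | C=C(CO)CO | starting material
8 | 2-{[(TBS)oxy]methyl}prop-2-en-1-ol | C=C(CO)CO[Si](C)(C)C(C)(C)C | intermediate
9 | tert-butyl{[2-(chloromethyl)prop-2-en-1-yl]oxy}dimethylsilane | C=C(CCl)CO[Si](C)(C)C(C)(C)C | intermediate
10 | ethyl 2-(hydroxymethyl)acrylate | C=C(CO)C(=O)OCC | starting material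
11 | ethyl 2-{[(TBDPS)oxy]methyl}acrylate | C=C(CO[Si](c1ccccc1)(c1ccccc1)C(C)(C)C)C(=O)OCC | intermediate
12 | 2-{[(TBDPS)oxy]methyl}acrylic acid | C=C(CO[Si](c1ccccc1)(c1ccccc1)C(C)(C)C)C(=O)O | intermediate
13 | prop-2-yn-1-ol | C#CCO | starting material
14 | (3-bromopropoxy)(tert-butyl)dimethylsilane | BrCCCO[Si](C)(C)C(C)(C)C | starting material
15 | 3-[(TBS)oxy]propylmagnesium bromide | Br[Mg]CCCO[Si](C)(C)C(C)(C)C | intermediate
16 | five-membered oxamagnesacycle (Mg bound to the vinylic CH and to the alkoxide O) | CC(C)(C)[Si](C)(C)OCCCC1=C[Mg]OC1 | intermediate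
17 | (Z)-2-{3-[(TBS)oxy]propyl}hexa-2,5-dien-1-ol | OC/C(=C\CC=C)CCCO[Si](C)(C)C(C)(C)C | intermediate
18 | (2Z)-6-(chloromethyl)-2-{3-[(TBS)oxy]propyl}-7-[(TBS)oxy]hepta-2,5-dien-1-ol (E/Z mixture at C5) | OC/C(=C\CC=C(CCl)CO[Si](C)(C)C(C)(C)C)CCCO[Si](C)(C)C(C)(C)C | intermediate
19 | 2-{[(TBDPS)oxy]methyl}acrylate ester of 18 | C=C(CO[Si](c1ccccc1)(c1ccccc1)C(C)(C)C)C(=O)OC/C(=C\CC=C(CCl)CO[Si](C)(C)C(C)(C)C)CCCO[Si](C)(C)C(C)(C)C | intermediate
20 | C8 trimethylsilyl ether of 21 | C=C(CO[Si](c1ccccc1)(c1ccccc1)C(C)(C)C)C(=O)OC/C(=C\C[C@H](C(=C)CO[Si](C)(C)C(C)(C)C)[C@@H](O[Si](C)(C)C)C/C(COC(C)=O)=C\I)CCCO[Si](C)(C)C(C)(C)C | intermediate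
21 | (7R,8S)-anti homoallylic alcohol | C=C(CO[Si](c1ccccc1)(c1ccccc1)C(C)(C)C)C(=O)OC/C(=C\C[C@H](C(=C)CO[Si](C)(C)C(C)(C)C)[C@@H](O)C/C(COC(C)=O)=C\I)CCCO[Si](C)(C)C(C)(C)C | intermediate
22 | (7R,8S)-triol | C=C(CO[Si](c1ccccc1)(c1ccccc1)C(C)(C)C)C(=O)OC/C(=C\C[C@H](C(=C)CO)[C@@H](O)C/C(COC(C)=O)=C\I)CCCO | intermediate
23 | trans α-methylene-γ-lactone acid, (2S,3R) in the lactone ring | C=C(CO[Si](c1ccccc1)(c1ccccc1)C(C)(C)C)C(=O)OC/C(=C\C[C@@H]1C(=C)C(=O)O[C@H]1C/C(COC(C)=O)=C\I)CCC(=O)O | intermediate
24 | bis(dimethylamine) adduct of 23 | CN(C)CC(CO[Si](c1ccccc1)(c1ccccc1)C(C)(C)C)C(=O)OC/C(=C\C[C@@H]1C(CN(C)C)C(=O)O[C@H]1C/C(COC(C)=O)=C\I)CCC(=O)O | intermediate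
25 | N-acyloxyphthalimide of 24 | CN(C)CC(CO[Si](c1ccccc1)(c1ccccc1)C(C)(C)C)C(=O)OC/C(=C\C[C@@H]1C(CN(C)C)C(=O)O[C@H]1C/C(COC(C)=O)=C\I)CCC(=O)ON1C(=O)c2ccccc2C1=O | intermediate
26 | masked macrocycle (7R,8S; C9/C2 cis on C1=C10, C3/C6 trans on C4=C5) | CN(C)CC(CO[Si](c1ccccc1)(c1ccccc1)C(C)(C)C)C(=O)OC/C1=C\C[C@@H]2C(CN(C)C)C(=O)O[C@H]2C/C(COC(C)=O)=C\CC1 | intermediate
27 | bis(trimethylammonium) diiodide of 26 | C[N+](C)(C)CC(CO[Si](c1ccccc1)(c1ccccc1)C(C)(C)C)C(=O)OC/C1=C\C[C@@H]2C(C[N+](C)(C)C)C(=O)O[C@H]2C/C(COC(C)=O)=C\CC1.[I-].[I-] | intermediate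
28 | TBDPS ether of the target | C=C(CO[Si](c1ccccc1)(c1ccccc1)C(C)(C)C)C(=O)OC/C1=C\C[C@@H]2C(=C)C(=O)O[C@H]2C/C(COC(C)=O)=C\CC1 | intermediate
29 | CNP0126545.1: (7R,8S)-14-acetoxy-15-[2-(hydroxymethyl)acryloyloxy]germacra-1(10),4,11(13)-trien-12,8-olide, 1(10)E and 4Z by sequence rule | C=C(CO)C(=O)OC/C1=C\C[C@@H]2C(=C)C(=O)O[C@H]2C/C(COC(C)=O)=C\CC1 | target

## Step count and risks

Total step count: 18. Longest linear sequence: 12 steps (4, 5, 9–18).

**Step 16.** Capture of the primary radical by the alkenylnickel centre of the same chain may be slower than hydrogen abstraction or chain-to-chain coupling. Zerovalent nickel may also begin to ionise the allylic esters as the product builds up. The fallback sets out from 25. Visible-light decarboxylative borylation with bis(catecholato)diboron in N,N-dimethylacetamide, followed by exchange with pinacol and Et3N, should give the primary alkyl pinacol boronate F1. An intramolecular Suzuki–Miyaura coupling of F1 [Pd(OAc)2, RuPhos, K3PO4, toluene–H2O, high dilution] then forms the same C1–C2 bond by a two-electron path and comes back to the route at 26.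

**Step 11.** The facial or the anti/syn selectivity of the catalytic allylation may be poor with this bulky chloride, and the aldehyde may drift into conjugation during a slow reaction. The fallback sets out from 19 and 6. A ligand-free addition with stoichiometric CrCl2 in THF, the classical anti-selective variant, should give the anti adduct as the racemate, that is 21 together with its (7S,8R)-enantiomer F2. Lipase-catalysed acylation with vinyl acetate should acetylate the (8R)-alcohol preferentially (C7 branch large, C9 methylene medium) to the acetate F3. This leaves 21, which is separated by chromatography, so the fallback comes back at 21.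

**Step 9.** Metathesis of the 1,1-disubstituted chloride may be sluggish, so that self-metathesis of the terminal alkene or migration of the skipped diene takes over. The fallback sets out from 17 and 8.
- MnO2 oxidation of 8 gives 2-{[(TBS)oxy]methyl}prop-2-enal F4.
- Cross metathesis of 17 with F4 (α-substituted acroleins are proven partners) gives the hydroxy enal F5.
- Steglich esterification with 12 gives the enal ester F6.
- Luche reduction (NaBH4, CeCl3·7H2O, MeOH, −40 °C) gives the allylic alcohol F7.
- Corey–Kim chlorination comes back to the route at 19.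

Further compounds
F1 | step 16 | primary alkyl pinacol boronate (Bpin on C2 in place of the acyloxyphthalimide carbonyl of 25) | CN(C)CC(CO[Si](c1ccccc1)(c1ccccc1)C(C)(C)C)C(=O)OC/C(=C\C[C@@H]1C(CN(C)C)C(=O)O[C@H]1C/C(COC(C)=O)=C\I)CCB1OC(C)(C)C(C)(C)O1
F2 | step 11 | (7S,8R)-enantiomer of 21 | C=C(CO[Si](c1ccccc1)(c1ccccc1)C(C)(C)C)C(=O)OC/C(=C\C[C@@H](C(=C)CO[Si](C)(C)C(C)(C)C)[C@H](O)C/C(COC(C)=O)=C\I)CCCO[Si](C)(C)C(C)(C)C
F3 | step 11 | C8 acetate of F2 | C=C(CO[Si](c1ccccc1)(c1ccccc1)C(C)(C)C)C(=O)OC/C(=C\C[C@@H](C(=C)CO[Si](C)(C)C(C)(C)C)[C@H](OC(C)=O)C/C(COC(C)=O)=C\I)CCCO[Si](C)(C)C(C)(C)C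
F4 | step 9 | 2-{[(TBS)oxy]methyl}prop-2-enal | C=C(C=O)CO[Si](C)(C)C(C)(C)C
F5 | step 9 | (2E,5Z)-7-hydroxy-2-{[(TBS)oxy]methyl}-6-{3-[(TBS)oxy]propyl}hepta-2,5-dienal | OC/C(=C\C/C=C(/C=O)CO[Si](C)(C)C(C)(C)C)CCCO[Si](C)(C)C(C)(C)C
F6 | step 9 | 2-{[(TBDPS)oxy]methyl}acrylate ester of F5 | C=C(CO[Si](c1ccccc1)(c1ccccc1)C(C)(C)C)C(=O)OC/C(=C\C/C=C(/C=O)CO[Si](C)(C)C(C)(C)C)CCCO[Si](C)(C)C(C)(C)C
F7 | step 9 | allylic alcohol from reduction of the aldehyde of F6 | C=C(CO[Si](c1ccccc1)(c1ccccc1)C(C)(C)C)C(=O)OC/C(=C\C/C=C(/CO)CO[Si](C)(C)C(C)(C)C)CCCO[Si](C)(C)C(C)(C)C
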